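## The problem

Target 25 is a depside. The carboxyl carbon on C1 of ring A is joined as an aryl ester to the C4' oxygen of ring B, a 2,4-dihydroxy-3,6-dimethylbenzoic acid unit whose C2' hydroxyl and C1' carboxylic acid stay free. Ring A is a pentasubstituted benzene (C1 carboxyl, C2 OMe, C3 CH2OH, C4 OMe, C5 H, C6 CH3). Its acid has two ortho substituents, so the ester bond must be made from a hindered acyl donor and at one of two phenols. There is no stereocenter, so the selectivity problems are regiochemical: placing a one-carbon unit on C3, between two oxygen-bearing carbons, and acylating O4' but not O2'. Three groups limit the reagents. The depside ester is cleaved by hydroxide, alkoxides and warm amines; the 2,6-dimethoxybenzylic C–O bond at C3 ionises in acid and is at risk under hydrogenolysis; the salicylic acid of ring B loses CO2 in hot acid. Both carboxyl groups therefore need protection that leaves under neutral conditions, and the benzylic alcohol must be unmasked without acid. Ring B can be bought as its methyl ester 19, so the real construction problem is ring A. Its pattern is what a vinylketene and an alkoxyalkyne give on union: the ketene supplies C2 as its carbonyl carbon and C5, C6 and C1 as its alkene, and the alkyne supplies C3 and C4.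

## Retrosynthesis

**Protecting groups, 25 back to 23.** The ring B carboxyl is carried as an allyl ester and the C3 benzylic alcohol as a triisopropylsilyl ether, so 25 comes from 24 and 24 from 23. A methyl ester would need saponification, which the depside does not survive. A benzyl ester would need hydrogenolysis, which threatens the activated benzylic C–O bond. The allyl ester leaves with zerovalent palladium and a neutral sulfinate, and the silyl ether with buffered fluoride.

**Depside bond, 23 back to 18 and 21.** Cutting the C1(=O)–O4' bond gives ring A acid 18 and ring B phenol 21, two fragments of similar size. This is the most convergent cut and puts the only ester-forming step late. The forward reaction must activate a 2,6-disubstituted acid without acid (acid chloride 22 from a neutral α-chloroenamine) and must choose O4' over O2'. The O2' hydroxyl is hydrogen-bonded to the ester carbonyl and flanked on both sides, which should secure this.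

**Ring B, 21 back to 19.** Allyl ester 21 comes from commercial methyl ester 19 by saponification to acid 20 and carboxylate alkylation. No C–C bond is made.

**Ring A adjustments, 18 back to 16.** Acid 18 comes from allyl ester 17 by palladium-catalysed deallylation, and 17 from phenol 16 by O-methylation at C2. The allyl ester is chosen because a benzoate with two ortho substituents resists hydrolysis, whereas allyl cleavage takes place at the allyl carbon and is indifferent to that hindrance.

**Ring A construction, 16 back to 7 and 11.** The C1–C2, C2–C3 and C4–C5 bonds are cut together. Phenol 16 then falls into diazoketone 7, which carries C1, C6, C5 and C2 with the methyl and the ester, and ynol ether 11, which carries C3 and C4 with the CH2OSi and OMe groups. The neighbouring option is electrophilic substitution on an orsellinate, which gives C3/C5 mixtures and leaves the two oxygens to be told apart. Here the alkyne polarity fixes the carbon between the oxygens, and O2 and O4 arrive already differentiated as phenol and methyl ether. Both precursors are acyclic and have five or six carbons. The forward reaction must generate the vinylketene cleanly and keep the E alkene geometry.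

**Diazoketone, 7 back to 1 and 4.** The diazo group is put on the methyl ketone of 5 by detrifluoroacetylative diazo transfer through 6. Acylation of diazomethane by an unsaturated acid chloride is avoided because diazomethane adds to such electron-poor alkenes. Enone 5 is cut at its C=C bond into butane-2,3-dione 4 and ylide 3, made from allyl bromoacetate 1 through salt 2.

**Alkyne, 11 back to 8.** Silyl ether 11 comes from alcohol 10. The C–C bond of 10 is cut to formaldehyde and lithium methoxyacetylide 9, which is made in the flask from chloroacetaldehyde dimethyl acetal 8 by double elimination.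

## Roads not taken

**Alternative 1:** Ring B is built by base-induced aldol aromatisation of a dioxinone-masked triketo acid, 6-(3,5-dioxohexan-2-yl)-2,2-dimethyl-4H-1,3-dioxin-4-one A2. The aldol joins C1' to the C6' ketone carbon and gives 7-hydroxy-2,2,5,8-tetramethyl-4H-1,3-benzodioxin-4-one A1.
- Merit: A1 has only the C4' hydroxyl free, so the depside acylation has no choice to make. On this point it is better than the chosen plan, which relies on the hydrogen-bonded, flanked O2' hydroxyl of 21 being less reactive and holds a protecting-group fallback.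
- Weak points: A2 needs several steps and a regioselective C-methylation between two carbonyls, yet it delivers a ring that is sold as 19. The benzodioxinone must be opened at the end with hydroxide or alkoxide, which also attacks the depside ester. Ring A, the hard part, is not addressed.

**Alternative 2:** Ring A is taken from a symmetrical aryl bromide, [(4-bromo-2,6-dimethoxyphenyl)methoxy]tri(propan-2-yl)silane A4. Lithium 2,2,6,6-tetramethylpiperidide generates the C1–C6 aryne, MeLi adds at C6 (directed by the C2 methoxy group) and CO2 traps the C1 aryllithium. The product is 2,4-dimethoxy-6-methyl-3-{[(triisopropylsilyl)oxy]methyl}benzoic acid A3, the same structure as acid 18.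
- Merit: A3 would be reached in about half the eight steps the chosen plan spends on 18, with no photochemistry and no diazo compound. In step count this road is better.
- Weak points: the key step rests on one organolithium process winning over several others: bromine–lithium exchange of A4 with MeLi, addition of the amide to the aryne, and protonation or aryne addition of the new aryllithium before CO2 arrives. No ring is formed, so the substitution pattern must already be in the arene.
- What the chosen plan sets against it: every substituent position follows from the connectivity of two acyclic partners and from a polarised cycloaddition, and the carboxyl arrives already protected as the ester needed later.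

**Alternative 3:** Ring B is built onto the ring A acid by a Diels–Alder reaction. The enol ester diene, 4-methoxy-3-methyl-4-[(trimethylsilyl)oxy]buta-1,3-dien-2-yl 2,4-dimethoxy-6-methyl-3-{[(triisopropylsilyl)oxy]methyl}benzoate A6, adds to allyl but-2-ynoate A7 and forms C1'–C2' and C5'–C6'. Collapse of the silyl ketal then gives allyl 4-[(2,4-dimethoxy-6-methyl-3-{[(triisopropylsilyl)oxy]methyl}benzoyl)oxy]-2-hydroxy-3,6-dimethylbenzoate A5, identical with 23.
- Merit: the depside ester is in place before ring B exists, so no phenol selectivity arises, and ring B is formed with full regiocontrol. In that respect it equals or betters step 11 of the chosen plan.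
- Weak points: A6 needs the ring A acid first, so ring A is still unsolved. The hindered acid must O-acylate a β-keto ester enolate. The enol ester must then survive γ-deprotonation and silylation, where acyl transfer is likely. A 3-acyloxy diene with a β-methyl ynoate is a sluggish pair that needs prolonged heating. The road replaces three steps on a purchasable ring with a longer, more fragile sequence.

Key step: step 6

## Route

Remark: ring A is numbered from the carboxyl-bearing carbon C1 to the methyl-bearing carbon C6, and ring B with primed numbers. Diazoketone 7 and the sulfonyl azide are assumed to be handled in solution and not distilled.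

Step 1
Reactants: 1 allyl bromoacetate
Product: 3 allyl 2-(triphenyl-λ5-phosphanylidene)acetate, via phosphonium bromide 2 (not isolated)
Conditions: PPh3, toluene, 25 °C; then 1 M NaOH, CH2Cl2/H2O, 0 °C
Reagents that add atoms: triphenylphosphine, c1ccc(cc1)P(c1ccccc1)c1ccccc1
Why: SN2 quaternisation of PPh3 by the α-bromo ester and deprotonation of the acidic salt with cold hydroxide give the stabilised ylide; standard Wittig reagent preparation, and the allyl ester survives brief cold base.

Step 2
Reactants: 3 allyl 2-(triphenyl-λ5-phosphanylidene)acetate; 4 butane-2,3-dione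
Product: 5 allyl (E)-3-methyl-4-oxopent-2-enoate
Conditions: 4 (2 equiv), CH2Cl2, 25 °C
Reagents that add atoms: none
Why: Wittig olefination of one carbonyl of the activated 1,2-diketone by a stabilised ylide; excess dione suppresses double olefination, and the ester should end up trans to the acetyl group (E), as is usual for stabilised ylides with this diketone.

Step 3
Reactants: 5 allyl (E)-3-methyl-4-oxopent-2-enoate
Product: 7 allyl (E)-5-diazo-3-methyl-4-oxopent-2-enoate, via trifluoroacetyl diketone 6 (not isolated)
Conditions: LiN(SiMe3)2, THF, −78 °C; CF3CO2CH2CF3, −78 °C; aq HCl work-up; then MsN3, Et3N, H2O, MeCN, 25 °C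
Reagents that add atoms: methanesulfonyl azide, CS(=O)(=O)N=[N+]=[N-]
Why: Detrifluoroacetylative diazo transfer: kinetic deprotonation of the methyl ketone and Claisen trifluoroacetylation give 6, which takes the diazo group from the sulfonyl azide and loses the trifluoroacetyl group as the sulfonyl amide. This is the standard route to α,β-unsaturated diazoketones and avoids diazomethane, which would add to the alkene.

Step 4
Reactants: 8 2-chloro-1,1-dimethoxyethane (chloroacetaldehyde dimethyl acetal)
Product: 10 3-methoxyprop-2-yn-1-ol, via lithium methoxyacetylide 9 (not isolated)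
Conditions: Et2NH, n-BuLi, THF, 0 °C; 8, 0 °C; (CH2O)n, −78 → 20 °C; aq NaHCO3
Reagents that add atoms: formaldehyde (as paraformaldehyde), C=O
Why: Three equivalents of LiNEt2 eliminate HCl and methanol from the chloroacetal and deprotonate the resulting methoxyacetylene; the acetylide adds to formaldehyde (acetylide addition to a carbonyl). The work-up is kept basic because 3-alkoxypropargylic alcohols rearrange to acrylates in acid.

Step 5
Reactants: 10 3-methoxyprop-2-yn-1-ol
Product: 11 1-methoxy-3-[(triisopropylsilyl)oxy]prop-1-yne
Conditions: TIPSCl, imidazole, DMF, 0 → 25 °C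
Reagents that add atoms: chlorotriisopropylsilane, CC(C)[Si](Cl)(C(C)C)C(C)C
Why: Imidazole-promoted silylation of a primary alcohol under non-acidic conditions; the bulky silyl ether removes the acid-labile propargylic OH and lasts through all later steps.

Step 6
Reactants: 7 allyl (E)-5-diazo-3-methyl-4-oxopent-2-enoate; 11 1-methoxy-3-[(triisopropylsilyl)oxy]prop-1-yne
Product: 16 allyl 2-hydroxy-4-methoxy-6-methyl-3-{[(triisopropylsilyl)oxy]methyl}benzoate, via vinylketene 12 (not isolated), via cyclobutenone 13 (not isolated), via dienylketene 14 (not isolated), via cyclohexadienone 15 (not isolated)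
Conditions: hν (254 nm, low-pressure mercury lamp, quartz), ClCH2CH2Cl, 20 °C; then 80 °C
Reagents that add atoms: none
Why: Irradiation expels N2 from 7 and the alkenyl group migrates (photochemical Wolff rearrangement) to give vinylketene 12 with the E alkene retained. The electron-rich ynol ether 11 adds across the ketene C=C bond in a (2+2) cycloaddition in which its carbon remote from oxygen bonds to the ketene carbonyl carbon, so cyclobutenone 13 carries the CH2OSi carbon next to the carbonyl; this forms the C2–C3 and C4–C5 bonds. Light or heat opens 13 by a 4π electrocyclic reaction to dienylketene 14, and the isomer with the alkenyl group turned inward closes ring A by a thermal 6π disrotatory electrocyclisation that forms the C1–C2 bond; dienone 15 then tautomerises to the chelated salicylate 16. The closest known reaction is the Danheiser benzannulation in its diazoketone form, which is established with alkoxy- and silyloxyalkynes. No stereocenter is formed, since the sp3 carbons of 13 and 15 are transient. The step needs regioselectivity in the (2+2) event, which the polarisation of the alkyne secures, and a triene geometry that can close: the E alkene of 7 puts H, not the ester, on the inside of the closing terminus and keeps the ester carbonyl away from the ketene, so closure to a 2-pyranone is blocked. The product phenol is chelated and flanked by the ester and the CH2OSi group, which should keep it from trapping ketene 12.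

Step 7
Reactants: 16 allyl 2-hydroxy-4-methoxy-6-methyl-3-{[(triisopropylsilyl)oxy]methyl}benzoate
Product: 17 allyl 2,4-dimethoxy-6-methyl-3-{[(triisopropylsilyl)oxy]methyl}benzoate
Conditions: MeI, K2CO3, DMF, 40 °C
Reagents that add atoms: iodomethane, CI
Why: Williamson O-methylation of the salicylate phenol; polar solvent and gentle warming overcome the hydrogen bond and the flanking groups, and the allyl ester and silyl ether are inert to carbonate.

Step 8
Reactants: 17 allyl 2,4-dimethoxy-6-methyl-3-{[(triisopropylsilyl)oxy]methyl}benzoate
Product: 18 2,4-dimethoxy-6-methyl-3-{[(triisopropylsilyl)oxy]methyl}benzoic acid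
Conditions: Pd(PPh3)4 (5 mol %), morpholine, THF, 25 °C; cold aq citric acid work-up
Reagents that add atoms: none
Why: Tsuji–Trost deallylation: zerovalent palladium ionises the allyl ester to a π-allyl complex that morpholine captures, so the hindered carboxyl is freed without attack at its carbonyl and without strong acid or base.

Step 9
Reactants: 19 methyl 2,4-dihydroxy-3,6-dimethylbenzoate
Product: 20 2,4-dihydroxy-3,6-dimethylbenzoic acid
Conditions: KOH, H2O/DMSO, 70 °C, N2; then HCl, 0 °C
Reagents that add atoms: water (as hydroxide), O
Why: Saponification of the hindered salicylate ester; the carboxylate salt is stable, and cold acidification under nitrogen avoids the decarboxylation that β-resorcylic acids undergo in hot acid.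

Step 10
Reactants: 20 2,4-dihydroxy-3,6-dimethylbenzoic acid
Product: 21 allyl 2,4-dihydroxy-3,6-dimethylbenzoate
Conditions: allyl bromide, KHCO3, DMF, 25 °C
Reagents that add atoms: allyl bromide, C=CCBr
Why: Bicarbonate ionises only the carboxylic acid, so SN2 alkylation gives the allyl ester and leaves both phenols free.

Step 11
Reactants: 18 2,4-dimethoxy-6-methyl-3-{[(triisopropylsilyl)oxy]methyl}benzoic acid; 21 allyl 2,4-dihydroxy-3,6-dimethylbenzoate
Product: 23 allyl 4-[(2,4-dimethoxy-6-methyl-3-{[(triisopropylsilyl)oxy]methyl}benzoyl)oxy]-2-hydroxy-3,6-dimethylbenzoate, via acid chloride 22 (not isolated)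
Conditions: Me2C=C(Cl)NMe2, CH2Cl2, 0 → 25 °C; then 21, Et3N, DMAP, CH2Cl2, 0 → 25 °C
Reagents that add atoms: none
Why: The α-chloroenamine converts the acid to chloride 22 without liberating HCl, which protects the acid-labile benzylic silyl ether; DMAP-catalysed acylation then occurs at the more acidic and less hindered O4' phenol, because the O2' hydroxyl is chelated to the ester and flanked on both sides (the usual selectivity in depside esterification).

Step 12
Reactants: 23 allyl 4-[(2,4-dimethoxy-6-methyl-3-{[(triisopropylsilyl)oxy]methyl}benzoyl)oxy]-2-hydroxy-3,6-dimethylbenzoate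
Product: 24 allyl 4-{[3-(hydroxymethyl)-2,4-dimethoxy-6-methylbenzoyl]oxy}-2-hydroxy-3,6-dimethylbenzoate
Conditions: Bu4NF, AcOH (1:1), THF, 0 → 25 °C
Reagents that add atoms: none
Why: Fluoride cleaves the Si–O bond; acetic acid buffers the liberated alkoxide so that the aryl ester, itself shielded by two ortho substituents, is not transesterified, and the medium is never acidic enough to ionise the benzylic alcohol.

Step 13
Reactants: 24 allyl 4-{[3-(hydroxymethyl)-2,4-dimethoxy-6-methylbenzoyl]oxy}-2-hydroxy-3,6-dimethylbenzoate
Product: 25 4-{[3-(hydroxymethyl)-2,4-dimethoxy-6-methylbenzoyl]oxy}-2-hydroxy-3,6-dimethylbenzoic acid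
Conditions: Pd(PPh3)4 (5 mol %), p-TolSO2Na, THF/MeOH, 25 °C; then cold 0.5 M HCl to pH 3
Reagents that add atoms: none
Why: Tsuji–Trost deallylation with sodium p-toluenesulfinate as a neutral, non-basic allyl acceptor; the depside ester, the free benzylic alcohol and the salicylic acid are untouched, and the acid is isolated by brief cold acidification and extraction.

## Compound list

1 | allyl bromoacetate | C=CCOC(=O)CBr | starting material
2 | [2-(allyloxy)-2-oxoethyl]triphenylphosphonium bromide | C=CCOC(=O)C[P+](c1ccccc1)(c1ccccc1)c1ccccc1.[Br-] | intermediate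
3 | allyl 2-(triphenyl-λ5-phosphanylidene)acetate | C=CCOC(=O)C=P(c1ccccc1)(c1ccccc1)c1ccccc1 | intermediate
4 | butane-2,3-dione | CC(=O)C(C)=O | starting material
5 | allyl (E)-3-methyl-4-oxopent-2-enoate | C=CCOC(=O)/C=C(\C)C(C)=O | intermediate
6 | allyl (E)-7,7,7-trifluoro-3-methyl-4,6-dioxohept-2-enoate | C=CCOC(=O)/C=C(\C)C(=O)CC(=O)C(F)(F)F | intermediate
7 | allyl (E)-5-diazo-3-methyl-4-oxopent-2-enoate | C=CCOC(=O)/C=C(\C)C(=O)C=[N+]=[N-] | intermediate
8 | 2-chloro-1,1-dimethoxyethane | COC(CCl)OC | starting material
9 | lithium methoxyacetylide | [Li]C#COC | intermediate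
10 | 3-methoxyprop-2-yn-1-ol | COC#CCO | intermediate
11 | 1-methoxy-3-[(triisopropylsilyl)oxy]prop-1-yne | COC#CCO[Si](C(C)C)(C(C)C)C(C)C | intermediate
12 | allyl (2E)-3-methyl-5-oxopenta-2,4-dienoate (vinylketene) | C=CCOC(=O)/C=C(\C)C=C=O | intermediate
13 | allyl (2E)-3-(2-methoxy-4-oxo-3-{[(triisopropylsilyl)oxy]methyl}cyclobut-2-en-1-yl)but-2-enoate (racemic) | C=CCOC(=O)/C=C(\C)C1C(=O)C(CO[Si](C(C)C)(C(C)C)C(C)C)=C1OC | intermediate
14 | allyl (2E,4E)-5-methoxy-3-methyl-7-oxo-6-{[(triisopropylsilyl)oxy]methyl}hepta-2,4,6-trienoate (dienylketene) | C=CCOC(=O)/C=C(\C)/C=C(/OC)C(=C=O)CO[Si](C(C)C)(C(C)C)C(C)C | intermediate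
15 | allyl 4-methoxy-6-methyl-2-oxo-3-{[(triisopropylsilyl)oxy]methyl}cyclohexa-3,5-diene-1-carboxylate (racemic) | C=CCOC(=O)C1C(=O)C(CO[Si](C(C)C)(C(C)C)C(C)C)=C(OC)C=C1C | intermediate
16 | allyl 2-hydroxy-4-methoxy-6-methyl-3-{[(triisopropylsilyl)oxy]methyl}benzoate | C=CCOC(=O)c1c(C)cc(OC)c(CO[Si](C(C)C)(C(C)C)C(C)C)c1O | intermediate
17 | allyl 2,4-dimethoxy-6-methyl-3-{[(triisopropylsilyl)oxy]methyl}benzoate | C=CCOC(=O)c1c(C)cc(OC)c(CO[Si](C(C)C)(C(C)C)C(C)C)c1OC | intermediate
18 | 2,4-dimethoxy-6-methyl-3-{[(triisopropylsilyl)oxy]methyl}benzoic acid | COc1cc(C)c(C(=O)O)c(OC)c1CO[Si](C(C)C)(C(C)C)C(C)C | intermediate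
19 | methyl 2,4-dihydroxy-3,6-dimethylbenzoate | COC(=O)c1c(C)cc(O)c(C)c1O | starting material
20 | 2,4-dihydroxy-3,6-dimethylbenzoic acid | Cc1cc(O)c(C)c(O)c1C(=O)O | intermediate
21 | allyl 2,4-dihydroxy-3,6-dimethylbenzoate | C=CCOC(=O)c1c(C)cc(O)c(C)c1O | intermediate
22 | 2,4-dimethoxy-6-methyl-3-{[(triisopropylsilyl)oxy]methyl}benzoyl chloride | COc1cc(C)c(C(=O)Cl)c(OC)c1CO[Si](C(C)C)(C(C)C)C(C)C | intermediate
23 | allyl 4-[(2,4-dimethoxy-6-methyl-3-{[(triisopropylsilyl)oxy]methyl}benzoyl)oxy]-2-hydroxy-3,6-dimethylbenzoate | COc1cc(C)c(C(=O)Oc2cc(C)c(C(=O)OCC=C)c(O)c2C)c(OC)c1CO[Si](C(C)C)(C(C)C)C(C)C | intermediate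
24 | allyl 4-{[3-(hydroxymethyl)-2,4-dimethoxy-6-methylbenzoyl]oxy}-2-hydroxy-3,6-dimethylbenzoate | COc1cc(C)c(C(=O)Oc2cc(C)c(C(=O)OCC=C)c(O)c2C)c(OC)c1CO | intermediate
25 | 4-{[3-(hydroxymethyl)-2,4-dimethoxy-6-methylbenzoyl]oxy}-2-hydroxy-3,6-dimethylbenzoic acid | COc1cc(C)c(C(=O)Oc2cc(C)c(C(=O)O)c(O)c2C)c(OC)c1CO | target

## Step count and risks

Total: 13 steps. Longest linear sequence: 9 steps (1, 2, 3, 6, 7, 8, 11, 12, 13 from allyl bromoacetate). The alkyne branch (steps 4 and 5) and the ring B branch (steps 9 and 10) are convergent.

**Step 6 (key step).**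
- What may go wrong: photochemical E to Z isomerisation of the enoate in 7 or 12 would turn the ester inward, slow the 6π closure and open the way to 2-pyranone formation. The electron-poor alkenyl group may migrate poorly in the Wolff step, so other carbene pathways could compete. Ketene 12 may dimerise or be trapped by 16. Cyclobutenone 13 may convert incompletely.
- Fallback, from alkyne 11 back to acid 18: the same ring bonds are formed thermally from a cyclobutenone that carries no ester. 3-Methylcyclobut-2-en-1-one F1 (from commercial 3-ethoxycyclobut-2-en-1-one with MeLi, then dilute acid) is heated with 11 in toluene at 80 °C to give 3-methoxy-5-methyl-2-{[(triisopropylsilyl)oxy]methyl}phenol F2. Magnesium-mediated ortho-formylation (MgCl2, Et3N, paraformaldehyde, MeCN, reflux) at the only free ortho position gives 2-hydroxy-4-methoxy-6-methyl-3-{[(triisopropylsilyl)oxy]methyl}benzaldehyde F3. Methylation (MeI, K2CO3, DMF) gives 2,4-dimethoxy-6-methyl-3-{[(triisopropylsilyl)oxy]methyl}benzaldehyde F4, and Pinnick oxidation (NaClO2, NaH2PO4, 2-methylbut-2-ene, t-BuOH/H2O) gives 18.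

**Step 3.**
- What may go wrong: deprotonation at the C3 methyl group (γ to the ester) in competition with the methyl ketone, and Michael addition of the enolate to the doubly activated alkene of 5, would lower the yield of diketone 6.
- Fallback, from 5 back to 7, without strong base: condensation of 5 with N,N-dimethylformamide dimethyl acetal (toluene, 90 °C) gives the enaminone allyl (2E,5E)-6-(dimethylamino)-3-methyl-4-oxohexa-2,5-dienoate F5. Cycloaddition of p-toluenesulfonyl azide to the enamine C=C bond and fragmentation of the triazoline (MeCN, 25 °C) releases 7 and the N-sulfonylformamidine.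

**Step 4.**
- What may go wrong: acid-induced rearrangement of alcohol 10 to an acrylate during work-up, loss of the small volatile alcohol, and consumption of formaldehyde by the diethylamine present.
- Fallback, from 8 back to 11, bypassing 10: elimination of 8 with NaNH2 in liquid NH3 gives methoxyethyne F6, which is distilled into THF, lithiated with n-BuLi at −78 °C to amine-free acetylide 9 and alkylated with commercial (triisopropylsiloxy)methyl chloride to give 11 directly.

**Step 11.**
- What may go wrong: slow acylation by the doubly ortho-substituted acid chloride, with competing acylation at O2' or decomposition of 22 on standing.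
- Fallback, from 21 back to 25, with O2' blocked and the O4' phenoxide formed stoichiometrically: selective silylation of the O4' hydroxyl (TIPSCl, imidazole) gives allyl 2-hydroxy-3,6-dimethyl-4-[(triisopropylsilyl)oxy]benzoate F7. Mitsunobu allylation of the O2' hydroxyl (allyl alcohol, PPh3, diisopropyl azodicarboxylate) gives allyl 2-(allyloxy)-3,6-dimethyl-4-[(triisopropylsilyl)oxy]benzoate F8, and Bu4NF at 0 °C gives allyl 2-(allyloxy)-4-hydroxy-3,6-dimethylbenzoate F9. Its sodium phenoxide (NaH, THF) is acylated with 22 to give allyl 2-(allyloxy)-4-[(2,4-dimethoxy-6-methyl-3-{[(triisopropylsilyl)oxy]methyl}benzoyl)oxy]-3,6-dimethylbenzoate F10. Buffered Bu4NF gives allyl 2-(allyloxy)-4-{[3-(hydroxymethyl)-2,4-dimethoxy-6-methylbenzoyl]oxy}-3,6-dimethylbenzoate F11, and Pd(PPh3)4 with p-TolSO2Na removes the allyl ester and the allyl ether together to give 25.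

**Step 12.**
- What may go wrong: cleavage or transesterification of the depside ester by fluoride or by the liberated alkoxide, or slow desilylation under buffering that forces harsher conditions.
- Fallback, from 18 back to 25, with the silyl group removed before the depside exists and replaced by a group that leaves in the final palladium step: Bu4NF (THF) converts 18 into 3-(hydroxymethyl)-2,4-dimethoxy-6-methylbenzoic acid F12. Allyl chloroformate and pyridine, followed by aqueous NaHCO3 to hydrolyse the mixed anhydride, give 3-({[(allyloxy)carbonyl]oxy}methyl)-2,4-dimethoxy-6-methylbenzoic acid F13. Activation with the α-chloroenamine and coupling with 21 as in step 11 give allyl 4-{[3-({[(allyloxy)carbonyl]oxy}methyl)-2,4-dimethoxy-6-methylbenzoyl]oxy}-2-hydroxy-3,6-dimethylbenzoate F14. Pd(PPh3)4 with p-TolSO2Na removes the allyl ester and the allyl carbonate in one operation to give 25.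

## Further compounds

F1 | step 6 | 3-methylcyclobut-2-en-1-one | CC1=CC(=O)C1
F2 | step 6 | 3-methoxy-5-methyl-2-{[(triisopropylsilyl)oxy]methyl}phenol | COc1cc(C)cc(O)c1CO[Si](C(C)C)(C(C)C)C(C)C
F3 | step 6 | 2-hydroxy-4-methoxy-6-methyl-3-{[(triisopropylsilyl)oxy]methyl}benzaldehyde | COc1cc(C)c(C=O)c(O)c1CO[Si](C(C)C)(C(C)C)C(C)C
F4 | step 6 | 2,4-dimethoxy-6-methyl-3-{[(triisopropylsilyl)oxy]methyl}benzaldehyde | COc1cc(C)c(C=O)c(OC)c1CO[Si](C(C)C)(C(C)C)C(C)C
F5 | step 3 | allyl (2E,5E)-6-(dimethylamino)-3-methyl-4-oxohexa-2,5-dienoate | C=CCOC(=O)/C=C(\C)C(=O)/C=C/N(C)C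
F6 | step 4 | methoxyethyne | COC#C
F7 | step 11 | allyl 2-hydroxy-3,6-dimethyl-4-[(triisopropylsilyl)oxy]benzoate | C=CCOC(=O)c1c(C)cc(O[Si](C(C)C)(C(C)C)C(C)C)c(C)c1O
F8 | step 11 | allyl 2-(allyloxy)-3,6-dimethyl-4-[(triisopropylsilyl)oxy]benzoate | C=CCOC(=O)c1c(C)cc(O[Si](C(C)C)(C(C)C)C(C)C)c(C)c1OCC=C
F9 | step 11 | allyl 2-(allyloxy)-4-hydroxy-3,6-dimethylbenzoate | C=CCOC(=O)c1c(C)cc(O)c(C)c1OCC=C
F10 | step 11 | allyl 2-(allyloxy)-4-[(2,4-dimethoxy-6-methyl-3-{[(triisopropylsilyl)oxy]methyl}benzoyl)oxy]-3,6-dimethylbenzoate | COc1cc(C)c(C(=O)Oc2cc(C)c(C(=O)OCC=C)c(OCC=C)c2C)c(OC)c1CO[Si](C(C)C)(C(C)C)C(C)C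
F11 | step 11 | allyl 2-(allyloxy)-4-{[3-(hydroxymethyl)-2,4-dimethoxy-6-methylbenzoyl]oxy}-3,6-dimethylbenzoate | COc1cc(C)c(C(=O)Oc2cc(C)c(C(=O)OCC=C)c(OCC=C)c2C)c(OC)c1CO
F12 | step 12 | 3-(hydroxymethyl)-2,4-dimethoxy-6-methylbenzoic acid | COc1cc(C)c(C(=O)O)c(OC)c1CO
F13 | step 12 | 3-({[(allyloxy)carbonyl]oxy}methyl)-2,4-dimethoxy-6-methylbenzoic acid | COc1cc(C)c(C(=O)O)c(OC)c1COC(=O)OCC=C
F14 | step 12 | allyl 4-{[3-({[(allyloxy)carbonyl]oxy}methyl)-2,4-dimethoxy-6-methylbenzoyl]oxy}-2-hydroxy-3,6-dimethylbenzoate | COc1cc(C)c(C(=O)Oc2cc(C)c(C(=O)OCC=C)c(O)c2C)c(OC)c1COC(=O)OCC=C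
A1 | alternative 1 | 7-hydroxy-2,2,5,8-tetramethyl-4H-1,3-benzodioxin-4-one | Cc1cc(O)c(C)c2OC(C)(C)OC(=O)c12
A2 | alternative 1 | 6-(3,5-dioxohexan-2-yl)-2,2-dimethyl-4H-1,3-dioxin-4-one | CC(=O)CC(=O)C(C)C1=CC(=O)OC(C)(C)O1
A3 | alternative 2 | 2,4-dimethoxy-6-methyl-3-{[(triisopropylsilyl)oxy]methyl}benzoic acid | COc1cc(C)c(C(=O)O)c(OC)c1CO[Si](C(C)C)(C(C)C)C(C)C
A4 | alternative 2 | [(4-bromo-2,6-dimethoxyphenyl)methoxy]tri(propan-2-yl)silane | COc1cc(Br)cc(OC)c1CO[Si](C(C)C)(C(C)C)C(C)C
A5 | alternative 3 | allyl 4-[(2,4-dimethoxy-6-methyl-3-{[(triisopropylsilyl)oxy]methyl}benzoyl)oxy]-2-hydroxy-3,6-dimethylbenzoate | COc1cc(C)c(C(=O)Oc2cc(C)c(C(=O)OCC=C)c(O)c2C)c(OC)c1CO[Si](C(C)C)(C(C)C)C(C)C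
A6 | alternative 3 | 4-methoxy-3-methyl-4-[(trimethylsilyl)oxy]buta-1,3-dien-2-yl 2,4-dimethoxy-6-methyl-3-{[(triisopropylsilyl)oxy]methyl}benzoate | C=C(OC(=O)c1c(C)cc(OC)c(CO[Si](C(C)C)(C(C)C)C(C)C)c1OC)C(C)=C(OC)O[Si](C)(C)C
A7 | alternative 3 | allyl but-2-ynoate | CC#CC(=O)OCC=C
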